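## The problem

Target **18** is a 1-aryl-1,2-dihydronaphthalene. Catechol ring A is fused to the half-saturated ring B, C1 carries a second catechol ring, C2 a free carboxylic acid, and the C3 carboxyl group, conjugated with the C3=C4 double bond, is esterified by the hydroxyl group of (S)-malic acid (**1**). Only two skeletal bonds join the two C6–C3 halves (C2–C3 and C1–C8a), so one of them must be made with closure of ring B, and the two ring carboxyl groups must be told apart because only the one at C3 bears the malate. There are three stereocentres: C1 (R) and C2 (S), trans to each other, and the malate carbon (S). The malate centre comes from the chiral pool and is too far from ring B to direct anything, but it turns every stereochemical error in ring B into a separable diastereomer. C2 can be set by asymmetric catalysis and can then control C1, since the C1 aryl group prefers the side opposite the C2 carboxyl group. Fragile points are the four phenols (oxidation), the C2–H bond, α to one carbonyl group and γ to another (epimerisation, double-bond migration, aromatisation), the C3=C4 bond (no hydrogenolysis), and the single ester linkage that must survive the unmasking of three acids and four phenols. The enabling feature is that C1 is a benzylic carbon with a para oxygen on its aryl ring and C3 lies between an ester and C4. With C4 written as a ketone, C3 becomes a 1,3-dicarbonyl carbon, so C1–C2–C3 is the opened form of a donor–acceptor cyclopropane, and the aryl group of that ketone is ring A, with C8a placed to close ring B on C1.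

## Retrosynthesis

**18 from 17.** No skeletal bond is cut; the last operation only unmasks. Phenols are carried as benzyl ethers and the three acids as tert-butyl esters in **17**, because both fall to one Lewis acid at low temperature without hydrogen, base or a nucleophile, so the C3=C4 bond and the malate ester linkage are left alone. Methyl ethers would allow purchased dimethoxy building blocks, but their cleavage needs harsher Lewis-acid treatment that endangers the one ester that must stay. The benzyl series costs one Wittig step on the short branch.

**17 from 14 (through 15).** The C3=C4 double bond is traced back to a C4 ketone, to be removed forward by reduction to alcohol **15** and dehydration. This adds no carbon but makes C3 of tetralone **14** a β-keto ester carbon, which is what the next cut needs. The forward steps must not touch C2, and the elimination must end in the conjugated position.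

**14 from 13.** The C1–C8a bond is cut and C1 is reconnected to C3, giving cyclopropane **13**. The neighbouring cut at C4–C4a (acylation of a diarylbutanoate) would require an open chain with three contiguous centres and differentiated esters. A cut at C2–C3 (coupling of two cinnamate units) offers no way to tell the carboxyl groups apart. In **13** ring A is still a simple benzoyl group, ring B is absent, and only the C2 centre must be correct, because C1 is re-formed and C3 is lost. The forward reaction must open the cyclopropane at C1–C3 only, close through carbon rather than oxygen, and place the aryl group trans to the C2 ester.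

**13 from 8 and 10 (through 11 and 12).** The C2–C3 bond and the temporary C1–C3 bond are cut together, as a Michael-initiated ring closure of bromo keto ester **8** onto enal **10** under amine catalysis. The C1–C2 bond comes intact from the E-alkene of **10**. The formyl group of **11** is the C2 carboxyl group at a lower oxidation level and is raised to acid **12** and protected as **13**. A carbenoid cyclopropanation of a cinnamate was set aside, because acceptor-substituted carbenoids add poorly to electron-poor alkenes and give no absolute control. The forward reaction must set the formyl-bearing carbon with high facial selectivity; the aryl/formyl trans relationship follows from the alkene geometry.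

**8 from 7; 7 from 5 and 2; 5 from 3 and 4; 2 from 1; 10 from 9.** The C3 carboxyl–oxygen bond to the malate is cut at the very start: acyl Meldrum's acid **5**, from acid **3** and Meldrum's acid **4**, delivers an acylketene to the hydroxyl group of di-tert-butyl malate **2**, made from **1**. Attaching the malate before any ring exists removes the late differentiation of two similar carboxyl groups. Enal **10** is one Wittig step from aldehyde **9**. The four starting materials **1**, **3**, **4** and **9** are catalogue compounds.

## Roads not taken

**Alternative 1:** The C2–C3 bond and a sacrificial C1–C4 bond would be made by intramolecular [2+2] photocycloaddition of tartrate bis-cinnamate **A1** (the enantiomer that furnishes the drawn cyclobutane configuration), giving the tartrate-bridged all-trans truxinate **A2**.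
- Merits: all carbon atoms of the target are assembled in very few steps from cheap material, the tether enforces head-to-head union, and the C2 symmetry of **A2** lets either aryl ring become ring A. In step count to a compound holding the whole skeleton this road beats the chosen plan.
- Weak points: **A2** is not the target skeleton. The C1–C4 bond must later be broken and C1–C8a made, and under acid or one-electron oxidation the easier fragmentation of a truxinate is cycloreversion to two cinnamates. A short tartrate tether more naturally gives the cis-fused photodimer than the all-trans one. The tartrate must then be removed and the malate placed only on the conjugated C3 carboxyl group, which is the less reactive of the two.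
- Comparison: the chosen plan is longer up to its key step, but that step makes the real ring B bond with the malate already on C3 and the C2 carboxyl group protected differently.

**Alternative 2:** Ring A would be built by a cobalt-mediated [2+2+2] cocyclisation of 1,7-diyne **A3** with diboryl alkyne **A4**, forming C4a–C8a, C5–C6 and C7–C8 and giving diboryl dihydronaphthalene **A5**.
- Merits: rings A and B close together, the placement of the ring A oxygens is unambiguous, and oxidation of the two carbon–boron bonds to phenols is gentler than any ether cleavage. In these two respects it is better than the chosen plan.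
- Weak points: **A3** must already hold both ring stereocentres, a Z-enyne and the malate ester. Its C1 is at once benzylic and propargylic and should racemise or slip to an allene, and its C2 is α to an ester and allylic. Making **A3** as one stereoisomer would be longer than the whole chosen route. The cocyclisation with a bulky diboryl alkyne usually needs much metal, heat and light, and the conjugated enyne can itself enter the cycloaddition.
- Comparison: the chosen plan accepts a Friedel–Crafts regiochemistry question and a final ether cleavage, and sets against them purchased arenes, a catalytic key step and a precursor with a single decisive stereocentre.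

**Alternative 3:** C1–C8a and C4–C4a would be cut, so that veratrole **A7** is stitched under superacid to the lactone bis-electrophile **A6** (an aryl paraconate with an aminomethylene group and an oxazolidinone imide), giving dihydronaphthalene acid **A8**.
- Merits: it is convergent, ring A comes from the simplest arene, and two bonds and ring B form in one pot. The C3 acid emerges free while C2 is an imide, so the carboxyl groups are differentiated as well as in the chosen plan. The alkene forms directly, which saves the ketone reduction and dehydration.
- Weak points: after the first alkylation C1 bears two identical dialkoxyphenyl groups, so the C1 configuration of **A6** is erased. It is then decided only by which of two diastereotopic rings attacks, under superacid, next to a C2 centre that can epimerise. The end game needs esterification of a hindered conjugated acid with the secondary alcohol **2**, then imide hydrolysis in the presence of that new ester, then ether cleavage.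
- Comparison: the chosen plan pays two extra steps for removing the ketone, but it has the malate ester in place before ring closure, only one aryl group at C1 and a mild catalytic Lewis acid.

Key step: step 9

Remark on the chemistry: the configuration of the quaternary cyclopropane carbon in **11**–**13** (the later C3) is not controlled in step 6 and does not matter, because step 9 planarises it. The formulas show the epimer with the aroyl group cis to the aryl group; the other epimer would be carried through steps 7–9 with it.

Step 1
Reactants: 1 (S)-malic acid
Product: 2 di-tert-butyl (2S)-2-hydroxybutanedioate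
Conditions: tBuOC(=NiPr)NHiPr (3 equiv), THF, rt → 40 °C
Reagents that add atoms: O-tert-butyl-N,N'-diisopropylisourea, CC(C)NC(=NC(C)C)OC(C)(C)C
Why: Isourea esterification: each carboxylic acid protonates the isourea and is tert-butylated within the ion pair, whereas the secondary alcohol is not acidic enough to react; the stereocentre is not involved.

Step 2
Reactants: 3 3,4-bis(benzyloxy)benzoic acid; 4 Meldrum's acid
Product: 5 5-{[3,4-bis(benzyloxy)phenyl](hydroxy)methylidene}-2,2-dimethyl-1,3-dioxane-4,6-dione
Conditions: DCC, DMAP, CH2Cl2, 0 °C → rt; cold aq. KHSO4 wash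
Reagents that add atoms: none
Why: Carbodiimide-mediated C-acylation of Meldrum's acid, a standard route to acyl Meldrum's acids; the product is isolated as its stable enol and used without chromatography.

Step 3
Reactants: 5 acyl Meldrum's acid; 2 di-tert-butyl (2S)-2-hydroxybutanedioate
Product: 7 di-tert-butyl (2S)-2-({3-[3,4-bis(benzyloxy)phenyl]-3-oxopropanoyl}oxy)butanedioate, via aroylketene 6 (not isolated)
Conditions: toluene, 85 °C
Reagents that add atoms: none
Why: Thermolysis of the acyl Meldrum's acid releases acetone and CO2 and gives an acylketene that is trapped by the secondary hydroxyl group of 2 (acylketene alcoholysis to a β-keto ester); the conditions are neutral, so the tert-butyl esters and the malate centre are untouched.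

Step 4
Reactants: 7 β-keto ester
Product: 8 di-tert-butyl (2S)-2-({3-[3,4-bis(benzyloxy)phenyl]-2-bromo-3-oxopropanoyl}oxy)butanedioate (both epimers at the brominated carbon)
Conditions: NBS (1.0 equiv), Mg(ClO4)2 (10 mol%), EtOAc/MeCN, 0 °C
Reagents that add atoms: N-bromosuccinimide, O=C1CCC(=O)N1Br
Why: Electrophilic α-bromination of the magnesium-chelated enol of a β-keto ester; the acyl-deactivated arene and the benzyl ethers do not compete, and the configuration at the brominated carbon is irrelevant because it becomes an enolate in step 6.

Step 5
Reactants: 9 3,4-bis(benzyloxy)benzaldehyde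
Product: 10 (E)-3-[3,4-bis(benzyloxy)phenyl]prop-2-enal
Conditions: Ph3P=CHCHO, toluene, 80 °C
Reagents that add atoms: (triphenylphosphoranylidene)acetaldehyde, O=CC=P(c1ccccc1)(c1ccccc1)c1ccccc1
Why: Wittig two-carbon homologation with a stabilised ylide, which gives the E-enal; the aldehyde is kept in slight excess to hold back a second homologation.

Step 6
Reactants: 8 α-bromo β-keto ester; 10 (E)-3-[3,4-bis(benzyloxy)phenyl]prop-2-enal
Product: 11 (2S)-1,4-di-tert-butoxy-1,4-dioxobutan-2-yl (1R,2R,3S)-1-[3,4-bis(benzyloxy)benzoyl]-2-[3,4-bis(benzyloxy)phenyl]-3-formylcyclopropane-1-carboxylate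
Conditions: (R)-α,α-diphenylprolinol trimethylsilyl ether (20 mol%), 2,6-lutidine (1.2 equiv), CH2Cl2, 0 °C → rt
Reagents that add atoms: none
Why: Aminocatalytic Michael-initiated ring closure, known for enals with 2-bromo-1,3-dicarbonyl compounds: the enol of 8 adds to the β-carbon of the iminium ion of 10 on the face away from the diphenyl(silyloxy)methyl group, and the resulting enamine displaces bromide in a 3-exo-tet closure. The E-geometry of 10 places aryl and formyl trans, and the (R)-catalyst sets the formyl-bearing carbon (later C2) as S and the aryl-bearing carbon as R; the weak base 2,6-lutidine is used to avoid amine-induced opening of the product.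

Step 7
Reactants: 11 cyclopropane aldehyde
Product: 12 (1R,2R,3S)-1-[3,4-bis(benzyloxy)benzoyl]-2-[3,4-bis(benzyloxy)phenyl]cyclopropane-1,3-dicarboxylic acid 1-[(2S)-1,4-di-tert-butoxy-1,4-dioxobutan-2-yl] monoester (free acid at C3)
Conditions: NaClO2, NaH2PO4, 2-methyl-2-butene, t-BuOH/H2O, 0 °C → rt
Reagents that add atoms: sodium chlorite, [Na+].[O-]Cl=O
Why: Pinnick oxidation converts the aldehyde to the acid under buffered conditions that do not epimerise the α-carbon or open the cyclopropane; the alkene scavenger removes hypochlorous acid before it can chlorinate the electron-rich rings.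

Step 8
Reactants: 12 cyclopropane acid
Product: 13 3-tert-butyl 1-[(2S)-1,4-di-tert-butoxy-1,4-dioxobutan-2-yl] (1R,2R,3S)-1-[3,4-bis(benzyloxy)benzoyl]-2-[3,4-bis(benzyloxy)phenyl]cyclopropane-1,3-dicarboxylate
Conditions: tBuOC(=NiPr)NHiPr (2 equiv), CH2Cl2, rt
Reagents that add atoms: O-tert-butyl-N,N'-diisopropylisourea, CC(C)NC(=NC(C)C)OC(C)(C)C
Why: Isourea esterification as in step 1; it needs no added acid or base, so the acid-sensitive donor–acceptor cyclopropane and the C3 centre of the ring survive.

Step 9
Reactants: 13 cyclopropane triester
Product: 14 2-tert-butyl 3-[(2S)-1,4-di-tert-butoxy-1,4-dioxobutan-2-yl] (1R,2S,3R)-6,7-bis(benzyloxy)-1-[3,4-bis(benzyloxy)phenyl]-4-oxo-1,2,3,4-tetrahydronaphthalene-2,3-dicarboxylate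
Conditions: Sc(OTf)3 (10 mol%), CH2Cl2, 0 °C → rt
Reagents that add atoms: none
Why: Sc(OTf)3 chelates the two carbonyl groups on the quaternary carbon and heterolyses the ring bond between this carbon and the aryl-bearing carbon (the later C1–C3 bond), giving a para-benzyloxybenzyl cation at C1 and a scandium enolate over C3–C4. The aroyl ring, whose carbonyl group is now part of the enolate and no longer withdraws as a ketone, attacks C1 through its ring carbon ortho to the acyl group and para to a benzyloxy group; re-aromatisation and protonation at C3 give tetralone 14. The closest known reaction type is the Lewis-acid ring opening with Friedel–Crafts closure of aryl 2-arylcyclopropyl ketones to 4-aryl-1-tetralones (formal homo-Nazarov cyclisation). Ring B closes as a six-membered ring by a 6-endo-trig cation–arene cyclisation in which the C4a–C8a bond of the arene becomes part of the new ring. C2 does not take part and keeps the configuration set in step 6; the new C1 centre is controlled by C2, because the planar cation closes with its aryl group on the face opposite the C2 ester (pseudo-equatorial in a half-chair transition state), which gives the 1,2-trans product, and the enolisable C3 centre settles in the all-trans keto form or as the enol. The step needs C1–C3 rather than C1–C2 cleavage, secured by the chelating 1,3-dicarbonyl unit that makes C3 the better anion site; C- rather than O-attack on the cation, secured because the dihydrofuran from O-attack re-ionises under the same catalyst and drains into the arylated product; and attack para rather than ortho to the benzyloxy group, secured by the crowding of the alternative ring carbon between two substituents. Mild catalytic conditions are chosen so that the tert-butyl esters and benzyl ethers stay on.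

Step 10
Reactants: 14 tetralone
Product: 15 2-tert-butyl 3-[(2S)-1,4-di-tert-butoxy-1,4-dioxobutan-2-yl] (1R,2S,3R)-6,7-bis(benzyloxy)-1-[3,4-bis(benzyloxy)phenyl]-4-hydroxy-1,2,3,4-tetrahydronaphthalene-2,3-dicarboxylate (both C4 epimers)
Conditions: NaBH4, THF/MeOH, −20 → 0 °C
Reagents that add atoms: none
Why: Borohydride reduction of the aryl ketone of a 2-alkoxycarbonyl-1-tetralone; esters are not reduced at this temperature, C2 is not enolised, and the configurations at C3 and C4 are of no consequence because both carbons become sp2 in step 11.

Step 11
Reactants: 15 benzylic alcohol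
Product: 17 2-tert-butyl 3-[(2S)-1,4-di-tert-butoxy-1,4-dioxobutan-2-yl] (1R,2S)-6,7-bis(benzyloxy)-1-[3,4-bis(benzyloxy)phenyl]-1,2-dihydronaphthalene-2,3-dicarboxylate, via C4 mesylate 16 (not isolated)
Conditions: MsCl, Et3N, CH2Cl2, 0 °C → rt
Reagents that add atoms: none
Why: Mesylation and elimination of a β-hydroxy ester: the C4 mesylate is benzylic, activated by the para benzyloxy group at C7, and β to the C3 ester, so it eliminates under triethylamine to the alkene conjugated with both arene and ester. The base is too weak to remove the C2 proton quickly, and the 1,2-trans arrangement is the more stable one.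

Step 12
Reactants: 17 protected dihydronaphthalene
Product: 18 (2S)-2-{[(3S,4R)-3-carboxy-4-(3,4-dihydroxyphenyl)-6,7-dihydroxy-3,4-dihydronaphthalene-2-carbonyl]oxy}butanedioic acid (target; 1R,2S in the ring B numbering used here)
Conditions: BCl3, C6HMe5, CH2Cl2, −78 → 0 °C; aq. work-up under argon
Reagents that add atoms: none
Why: Lewis-acid debenzylation of aryl benzyl ethers with pentamethylbenzene as a non-basic benzyl cation scavenger, run at −78 °C; on warming to 0 °C the tert-butyl esters ionise as well. No hydrogen, base or nucleophile is present, so the C3=C4 bond, the C2 centre and the secondary-alkyl ester linkage to the malate are expected to remain.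

## Compound list

1 | (S)-malic acid | O=C(O)C[C@H](O)C(=O)O | starting material
2 | di-tert-butyl (2S)-2-hydroxybutanedioate | CC(C)(C)OC(=O)C[C@H](O)C(=O)OC(C)(C)C | intermediate
3 | 3,4-bis(benzyloxy)benzoic acid | OC(=O)c1ccc(OCc2ccccc2)c(OCc2ccccc2)c1 | starting material
4 | Meldrum's acid (2,2-dimethyl-1,3-dioxane-4,6-dione) | CC1(C)OC(=O)CC(=O)O1 | starting material
5 | 5-{[3,4-bis(benzyloxy)phenyl](hydroxy)methylidene}-2,2-dimethyl-1,3-dioxane-4,6-dione | CC1(C)OC(=O)C(=C(O)c2ccc(OCc3ccccc3)c(OCc3ccccc3)c2)C(=O)O1 | intermediate
6 | 3-[3,4-bis(benzyloxy)phenyl]-3-oxoprop-1-en-1-one (aroylketene, not isolated) | O=C=CC(=O)c1ccc(OCc2ccccc2)c(OCc2ccccc2)c1 | intermediate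
7 | di-tert-butyl (2S)-2-({3-[3,4-bis(benzyloxy)phenyl]-3-oxopropanoyl}oxy)butanedioate | CC(C)(C)OC(=O)C[C@H](OC(=O)CC(=O)c1ccc(OCc2ccccc2)c(OCc2ccccc2)c1)C(=O)OC(C)(C)C | intermediate
8 | di-tert-butyl (2S)-2-({3-[3,4-bis(benzyloxy)phenyl]-2-bromo-3-oxopropanoyl}oxy)butanedioate (both epimers at CBr) | CC(C)(C)OC(=O)C[C@H](OC(=O)C(Br)C(=O)c1ccc(OCc2ccccc2)c(OCc2ccccc2)c1)C(=O)OC(C)(C)C | intermediate
9 | 3,4-bis(benzyloxy)benzaldehyde | O=Cc1ccc(OCc2ccccc2)c(OCc2ccccc2)c1 | starting material
10 | (E)-3-[3,4-bis(benzyloxy)phenyl]prop-2-enal | O=C/C=C/c1ccc(OCc2ccccc2)c(OCc2ccccc2)c1 | intermediate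
11 | (2S)-1,4-di-tert-butoxy-1,4-dioxobutan-2-yl (1R,2R,3S)-1-[3,4-bis(benzyloxy)benzoyl]-2-[3,4-bis(benzyloxy)phenyl]-3-formylcyclopropane-1-carboxylate (aryl trans to formyl, aroyl cis to aryl) | O=C[C@H]1[C@H](c2ccc(OCc3ccccc3)c(OCc3ccccc3)c2)[C@@]1(C(=O)c1ccc(OCc2ccccc2)c(OCc2ccccc2)c1)C(=O)O[C@@H](CC(=O)OC(C)(C)C)C(=O)OC(C)(C)C | intermediate
12 | (1R,2R,3S)-1-[3,4-bis(benzyloxy)benzoyl]-2-[3,4-bis(benzyloxy)phenyl]cyclopropane-1,3-dicarboxylic acid 1-[(2S)-1,4-di-tert-butoxy-1,4-dioxobutan-2-yl] monoester | OC(=O)[C@H]1[C@H](c2ccc(OCc3ccccc3)c(OCc3ccccc3)c2)[C@@]1(C(=O)c1ccc(OCc2ccccc2)c(OCc2ccccc2)c1)C(=O)O[C@@H](CC(=O)OC(C)(C)C)C(=O)OC(C)(C)C | intermediate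
13 | 3-tert-butyl 1-[(2S)-1,4-di-tert-butoxy-1,4-dioxobutan-2-yl] (1R,2R,3S)-1-[3,4-bis(benzyloxy)benzoyl]-2-[3,4-bis(benzyloxy)phenyl]cyclopropane-1,3-dicarboxylate (key-step precursor) | CC(C)(C)OC(=O)[C@H]1[C@H](c2ccc(OCc3ccccc3)c(OCc3ccccc3)c2)[C@@]1(C(=O)c1ccc(OCc2ccccc2)c(OCc2ccccc2)c1)C(=O)O[C@@H](CC(=O)OC(C)(C)C)C(=O)OC(C)(C)C | intermediate
14 | 2-tert-butyl 3-[(2S)-1,4-di-tert-butoxy-1,4-dioxobutan-2-yl] (1R,2S,3R)-6,7-bis(benzyloxy)-1-[3,4-bis(benzyloxy)phenyl]-4-oxo-1,2,3,4-tetrahydronaphthalene-2,3-dicarboxylate (key-step product) | CC(C)(C)OC(=O)C[C@H](OC(=O)[C@H]1C(=O)c2cc(OCc3ccccc3)c(OCc3ccccc3)cc2[C@@H](c2ccc(OCc3ccccc3)c(OCc3ccccc3)c2)[C@@H]1C(=O)OC(C)(C)C)C(=O)OC(C)(C)C | intermediate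
15 | 2-tert-butyl 3-[(2S)-1,4-di-tert-butoxy-1,4-dioxobutan-2-yl] (1R,2S,3R)-6,7-bis(benzyloxy)-1-[3,4-bis(benzyloxy)phenyl]-4-hydroxy-1,2,3,4-tetrahydronaphthalene-2,3-dicarboxylate (both C4 epimers) | CC(C)(C)OC(=O)C[C@H](OC(=O)[C@H]1C(O)c2cc(OCc3ccccc3)c(OCc3ccccc3)cc2[C@@H](c2ccc(OCc3ccccc3)c(OCc3ccccc3)c2)[C@@H]1C(=O)OC(C)(C)C)C(=O)OC(C)(C)C | intermediate
16 | C4 methanesulfonate of 15 (both C4 epimers, not isolated) | CC(C)(C)OC(=O)C[C@H](OC(=O)[C@H]1C(OS(C)(=O)=O)c2cc(OCc3ccccc3)c(OCc3ccccc3)cc2[C@@H](c2ccc(OCc3ccccc3)c(OCc3ccccc3)c2)[C@@H]1C(=O)OC(C)(C)C)C(=O)OC(C)(C)C | intermediate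
17 | 2-tert-butyl 3-[(2S)-1,4-di-tert-butoxy-1,4-dioxobutan-2-yl] (1R,2S)-6,7-bis(benzyloxy)-1-[3,4-bis(benzyloxy)phenyl]-1,2-dihydronaphthalene-2,3-dicarboxylate | CC(C)(C)OC(=O)C[C@H](OC(=O)C1=Cc2cc(OCc3ccccc3)c(OCc3ccccc3)cc2[C@@H](c2ccc(OCc3ccccc3)c(OCc3ccccc3)c2)[C@@H]1C(=O)OC(C)(C)C)C(=O)OC(C)(C)C | intermediate
18 | (2S)-2-{[(3S,4R)-3-carboxy-4-(3,4-dihydroxyphenyl)-6,7-dihydroxy-3,4-dihydronaphthalene-2-carbonyl]oxy}butanedioic acid | O=C(O)C[C@H](OC(=O)C1=Cc2cc(O)c(O)cc2[C@@H](c2ccc(O)c(O)c2)[C@@H]1C(=O)O)C(=O)O | target

## Step count and least certain steps

Total step count: 12. Longest linear sequence: 10 steps (3 → 5 → 7 → 8 → 11 → 12 → 13 → 14 → 15 → 17 → 18; the branch from 1 through 2 is equally long, the branch from 9 through 10 has 8 steps).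

**Step 9 (key step).** The most likely failure is diversion of the ring-opened zwitterion before the carbon–carbon closure, because the acyl-bearing ring is only a moderate nucleophile. The enolate oxygen can close onto C1 (Cloke–Wilson rearrangement), or the C2 proton can be lost to give an open-chain alkene, which would also erase the C2 centre. Partial loss of tert-butyl esters under the Lewis acid is a secondary risk. Fallback, from 13 back to 14: the isomerisation is run in two separate stages. A weak Lewis acid (Yb(OTf)3, CH2Cl2, low temperature) is used first to take 13 deliberately to the Cloke–Wilson product, the 4,5-trans-2-aryl-5-aryl-4,5-dihydrofuran-3,4-dicarboxylate F1, which is isolated. F1 is then re-ionised at its benzylic C5–O bond with TMSOTf in CH2Cl2 at −40 °C under high dilution. This regenerates the C1 cation next to a silyl enol ether that returns to the furan less readily, so the arene closure to 14 can be driven from a defined, storable intermediate. Both stages are known reaction types for donor-substituted acyl cyclopropanes and 2-aryl-2,3-dihydrofurans.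

**Step 6.** The electron-rich enal forms its iminium ion slowly, so low conversion, erosion of facial selectivity by an uncatalysed background addition, and amine-induced opening of the strained product are the likely problems. Fallback, from 7 and 9 back to 13: Knoevenagel condensation of 7 with 9 (piperidinium acetate, toluene, azeotropic removal of water) should give the arylidene β-keto ester F2. An ester-stabilised sulfonium ylide ((tert-butoxycarbonylmethyl)dimethylsulfonium bromide, K2CO3, MeCN) should convert F2 in a Corey–Chaykovsky-type cyclopropanation into the aryl/ester-trans cyclopropane. This delivers 13 together with the diastereomer of opposite ring configuration. The (S)-malate residue makes the two separable, at the cost of half the material. This detour gives up catalytic control of C2 but bypasses steps 4 to 8.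

**Step 11.** The activated benzylic mesylate may be substituted rather than eliminated, the two C4 epimers may eliminate at different rates, and the base may cause migration of the new double bond or epimerisation at C2. Fallback, from 14 back to 17, replacing steps 10 and 11: the enol form of the β-keto ester 14 is converted into the enol triflate F3 (NaH, PhNTf2, THF, 0 °C; only C3 is deprotonated). F3 is then reduced with formate under zerovalent palladium catalysis generated from Pd(OAc)2 and PPh3 (HCO2H, Et3N, DMF, 60 °C), which puts hydrogen on C4 and leaves the C3=C4 bond in place without creating or touching any stereocentre.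

**Step 12.** The tert-butyl esters may not be fully cleaved at the low temperature that protects the malate ester linkage, and on warming the tert-butyl cations may alkylate the freed catechol rings. Fallback, from 17 back to 18: the two deprotections are separated. Trifluoroacetic acid with anisole in CH2Cl2 at room temperature first removes the three tert-butyl esters while the phenols are still benzylated, giving the tetra-O-benzyl triacid F4. F4 is then debenzylated with BCl3 and pentamethylbenzene at −78 °C only and quenched cold.

## Further compounds

F1 | step 9 | 4-tert-butyl 3-[(2S)-1,4-di-tert-butoxy-1,4-dioxobutan-2-yl] 4,5-trans-2-[3,4-bis(benzyloxy)phenyl]-5-[3,4-bis(benzyloxy)phenyl]-4,5-dihydrofuran-3,4-dicarboxylate | CC(C)(C)OC(=O)[C@H]1[C@H](c2ccc(OCc3ccccc3)c(OCc3ccccc3)c2)OC(c2ccc(OCc3ccccc3)c(OCc3ccccc3)c2)=C1C(=O)O[C@@H](CC(=O)OC(C)(C)C)C(=O)OC(C)(C)C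
F2 | step 6 | di-tert-butyl (2S)-2-({2-[3,4-bis(benzyloxy)benzoyl]-3-[3,4-bis(benzyloxy)phenyl]prop-2-enoyl}oxy)butanedioate (E/Z mixture) | CC(C)(C)OC(=O)C[C@H](OC(=O)C(=Cc1ccc(OCc2ccccc2)c(OCc2ccccc2)c1)C(=O)c1ccc(OCc2ccccc2)c(OCc2ccccc2)c1)C(=O)OC(C)(C)C
F3 | step 11 | 2-tert-butyl 3-[(2S)-1,4-di-tert-butoxy-1,4-dioxobutan-2-yl] (1R,2S)-6,7-bis(benzyloxy)-1-[3,4-bis(benzyloxy)phenyl]-4-(trifluoromethanesulfonyloxy)-1,2-dihydronaphthalene-2,3-dicarboxylate | CC(C)(C)OC(=O)C[C@H](OC(=O)C1=C(OS(=O)(=O)C(F)(F)F)c2cc(OCc3ccccc3)c(OCc3ccccc3)cc2[C@@H](c2ccc(OCc3ccccc3)c(OCc3ccccc3)c2)[C@@H]1C(=O)OC(C)(C)C)C(=O)OC(C)(C)C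
F4 | step 12 | (2S)-2-{[(3S,4R)-6,7-bis(benzyloxy)-4-[3,4-bis(benzyloxy)phenyl]-3-carboxy-3,4-dihydronaphthalene-2-carbonyl]oxy}butanedioic acid | O=C(O)C[C@H](OC(=O)C1=Cc2cc(OCc3ccccc3)c(OCc3ccccc3)cc2[C@@H](c2ccc(OCc3ccccc3)c(OCc3ccccc3)c2)[C@@H]1C(=O)O)C(=O)O
A1 | alternative 1 | dimethyl threo-2,3-bis{[(E)-3-(3,4-dimethoxyphenyl)prop-2-enoyl]oxy}butanedioate (one enantiomer; tartrate drawn without its configuration here and in A2) | COC(=O)C(OC(=O)/C=C/c1ccc(OC)c(OC)c1)C(OC(=O)/C=C/c1ccc(OC)c(OC)c1)C(=O)OC
A2 | alternative 1 | tartrate-bridged all-trans truxinate (dimethyl ester) | COc1ccc(cc1OC)[C@@H]1[C@@H](c3ccc(OC)c(OC)c3)[C@H]2[C@H]1C(=O)OC(C(=O)OC)C(C(=O)OC)OC2=O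
A3 | alternative 2 | 1,7-diyne with Z-enyne, C1 aryl group, C2 tert-butyl ester and C3 malate ester | C#C/C=C(/C(=O)O[C@@H](CC(=O)OC(C)(C)C)C(=O)OC(C)(C)C)[C@@H](C(=O)OC(C)(C)C)[C@@H](C#C)c1ccc(OC)c(OC)c1
A4 | alternative 2 | bis(pinacolatoboryl)acetylene | CC1(C)OB(C#CB2OC(C)(C)C(C)(C)O2)OC1(C)C
A5 | alternative 2 | 6,7-diboryl dihydronaphthalene with all esters in place | CC(C)(C)OC(=O)C[C@H](OC(=O)C1=Cc2cc(B3OC(C)(C)C(C)(C)O3)c(B3OC(C)(C)C(C)(C)O3)cc2[C@@H](c2ccc(OC)c(OC)c2)[C@@H]1C(=O)OC(C)(C)C)C(=O)OC(C)(C)C
A6 | alternative 3 | trans-γ-(3,4-dimethoxyphenyl)-α-(dimethylaminomethylene) paraconate lactone with C2 benzyl-oxazolidinone imide | CN(C)/C=C1/C(=O)O[C@@H](c2ccc(OC)c(OC)c2)[C@@H]1C(=O)N1C(=O)OC[C@H]1Cc1ccccc1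
A7 | alternative 3 | veratrole (1,2-dimethoxybenzene) | COc1ccccc1OC
A8 | alternative 3 | 1-aryl-1,2-dihydronaphthalene with free C3 acid and C2 oxazolidinone imide | OC(=O)C1=Cc2cc(OC)c(OC)cc2[C@@H](c2ccc(OC)c(OC)c2)[C@@H]1C(=O)N1C(=O)OC[C@H]1Cc1ccccc1
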